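**Plan**

1. Target numbering: oxolane O1–C2(3,4-dimethoxyphenyl)–C3(CH3)–C4(CH3)–C5(4-hydroxy-3,5-dimethoxyphenyl), (2S,3S,4R,5R): aryls cis, methyls cis, each aryl trans to its neighbouring methyl.
2. Enabling feature: C2 is a benzylic ring carbon bearing an electron-rich aryl (cation-stabilising donor) and C5–O1 is the C=O of an aryl aldehyde in disguise. With two esters on C4, the unit C2–C3–C4 is a donor–acceptor cyclopropane.
3. Retrosynthesis: (i) both CH3 go back to CH2O, held as a cis-fused γ-lactone C4–C(=O)–O–CH2–C3, with a second ester on C4. (ii) O1–C2 and C4–C5 are cut together, giving 4-benzyloxy-3,5-dimethoxybenzaldehyde and a cis-2-aryl-3-(silyloxymethyl)cyclopropane-1,1-diester. (iii) The two cyclopropane bonds to the diester carbon are cut, giving dimethyl malonate and the cis cyclic sulfate of an erythro 1-arylglycerol. (iv) The aryl–carbinol bond is cut, giving an aryl Grignard reagent and (S)-glycerate.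
4. Forward order of rings: cyclic sulfate (auxiliary ring), then cyclopropane, then the oxolane by (3+2) annulation (the only ring of the target), then a temporary γ-lactone, which is opened and reduced to the two methyls before debenzylation.
5. Stereochemistry: C3 comes from (S)-glycerate (inverted once on cyclopropane closure). C2 comes from a chelation-controlled ketone reduction and is then inverted twice (malonate, aldehyde oxygen). C5 comes from the 2,5-cis closure of the annulation. C4 comes from the obligatory cis fusion of the lactone.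

Key step: step 8

Remark 1: O1 and C2–C5 in the Why lines are the target locants defined above; compound names carry their own IUPAC locants.
Remark 2: C3 is carried as CH2O–Si instead of CH3, because an ester on C4 between C3–CH3 and C5–aryl has no dependable facial or thermodynamic preference, whereas a lactone onto C3–CH2OH can only be cis-fused.
Remark 3: 3,4-dimethoxyphenylmagnesium bromide is taken as the commercial 0.5 M THF solution.

**Route**

Step 1
Reactants: 1 methyl (4S)-2,2-dimethyl-1,3-dioxolane-4-carboxylate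
Product: 2 (4S)-N-methoxy-N,2,2-trimethyl-1,3-dioxolane-4-carboxamide
Conditions: MeNH(OMe)·HCl (1.5 equiv), iPrMgCl (3 equiv), THF, −20 → 0 °C
Reagents that add atoms: N,O-dimethylhydroxylamine hydrochloride, CNOC.Cl
Why: Weinreb amide formation by aminolysis of the ester with the chloromagnesium amide, which is fast at low temperature and does not enolise the α-alkoxy stereocentre.

Step 2
Reactants: 2 (4S)-N-methoxy-N,2,2-trimethyl-1,3-dioxolane-4-carboxamide; 3 3,4-dimethoxyphenylmagnesium bromide
Product: 5 (2S)-1-(3,4-dimethoxyphenyl)-2,3-dihydroxypropan-1-one, via acetonide ketone 4 (not isolated)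
Conditions: 3 (1.3 equiv), THF, 0 °C; then 2 M aq HCl, rt
Reagents that add atoms: none
Why: Grignard addition to a Weinreb amide stops at the ketone because the magnesium-chelated tetrahedral intermediate collapses only on quenching, and the aqueous acid of the quench then hydrolyses the terminal isopropylidene acetal (acetal hydrolysis) at a stage where no acid-labile benzylic alcohol is present.

Step 3
Reactants: 5 (2S)-1-(3,4-dimethoxyphenyl)-2,3-dihydroxypropan-1-one
Product: 6 (2S)-3-[(tert-butyldiphenylsilyl)oxy]-1-(3,4-dimethoxyphenyl)-2-hydroxypropan-1-one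
Conditions: TBDPSCl (1.05 equiv), imidazole, CH2Cl2, 0 °C
Reagents that add atoms: tert-butyl(chloro)diphenylsilane, CC(C)(C)[Si](Cl)(c1ccccc1)c1ccccc1
Why: Silyl ether formation with a bulky chlorosilane discriminates the primary from the secondary hydroxyl on steric grounds and leaves the α-hydroxyl free for the chelation-controlled reduction.

Step 4
Reactants: 6 (2S)-3-[(tert-butyldiphenylsilyl)oxy]-1-(3,4-dimethoxyphenyl)-2-hydroxypropan-1-one
Product: 7 (1R,2S)-3-[(tert-butyldiphenylsilyl)oxy]-1-(3,4-dimethoxyphenyl)propane-1,2-diol (erythro)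
Conditions: Zn(BH4)2, Et2O, −20 → 0 °C; aq NH4Cl
Reagents that add atoms: none
Why: Chelation-controlled (Cram chelate) reduction of an α-hydroxy ketone: zinc ties the carbonyl and α-oxygen into a five-membered chelate (the silylated β-oxygen does not compete) and hydride enters from the face opposite the CH2OSi group, setting the carbinol centre anti to the C2 hydroxyl.

Step 5
Reactants: 7 (1R,2S)-3-[(tert-butyldiphenylsilyl)oxy]-1-(3,4-dimethoxyphenyl)propane-1,2-diol
Product: 9 (4S,5R)-4-{[(tert-butyldiphenylsilyl)oxy]methyl}-5-(3,4-dimethoxyphenyl)-1,3,2-dioxathiolane 2,2-dioxide, via cyclic sulfite 8 (not isolated)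
Conditions: SOCl2, Et3N, CH2Cl2, −20 → 0 °C; then RuCl3·xH2O (1 mol %), NaIO4, MeCN–H2O, 0 °C; crude product used at once
Reagents that add atoms: thionyl chloride, O=S(Cl)Cl; sodium periodate, [Na+].[O-]I(=O)(=O)=O
Why: Two-stage cyclic sulfate synthesis (cyclic sulfite from the diol, then RuO4-catalysed oxidation at sulfur) breaks no C–O bond of the diol, so the erythro diol gives the cis-4,5-disubstituted sulfate, and the cold, brief, buffered protocol is chosen to spare the dimethoxyarene and the ionisable benzylic C–O bond.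

Step 6
Reactants: 9 (4S,5R)-4-{[(tert-butyldiphenylsilyl)oxy]methyl}-5-(3,4-dimethoxyphenyl)-1,3,2-dioxathiolane 2,2-dioxide; 10 dimethyl malonate
Product: 12 dimethyl (2R,3R)-2-{[(tert-butyldiphenylsilyl)oxy]methyl}-3-(3,4-dimethoxyphenyl)cyclopropane-1,1-dicarboxylate (aryl and silyloxymethyl cis), via open-chain sulfate monoester 11 (not isolated)
Conditions: 10 (1.1 equiv), NaH (2.2 equiv), DME, 0 → 50 °C
Reagents that add atoms: sodium hydride, [Na+].[H-] (sodium counter-ion of the not-isolated salt 11 only; nothing of it remains in 12)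
Why: Double SN2 alkylation of the malonate anion by the cyclic sulfate (attack at the activated benzylic carbon, then 3-exo-tet displacement of the sulfate monoester by the regenerated malonate anion) inverts both carbinol centres, so the cis sulfate maps onto the cis-cyclopropane.

Step 7
Reactants: 13 syringaldehyde (4-hydroxy-3,5-dimethoxybenzaldehyde)
Product: 14 4-(benzyloxy)-3,5-dimethoxybenzaldehyde
Conditions: BnBr, K2CO3, DMF, rt
Reagents that add atoms: benzyl bromide, BrCc1ccccc1
Why: Williamson ether synthesis on the phenoxide masks the phenol with a group that survives Lewis acid, fluoride, hydride and sulfonylation and is removed last by hydrogenolysis.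

Step 8
Reactants: 12 dimethyl (2R,3R)-2-{[(tert-butyldiphenylsilyl)oxy]methyl}-3-(3,4-dimethoxyphenyl)cyclopropane-1,1-dicarboxylate; 14 4-(benzyloxy)-3,5-dimethoxybenzaldehyde
Product: 15 dimethyl (2S,4R,5S)-2-[4-(benzyloxy)-3,5-dimethoxyphenyl]-4-{[(tert-butyldiphenylsilyl)oxy]methyl}-5-(3,4-dimethoxyphenyl)oxolane-3,3-dicarboxylate (aryls cis; silyloxymethyl trans to the adjacent aryl)
Conditions: 14 (3 equiv), SnCl4 (10 mol %), CH2Cl2, −78 → −40 °C
Reagents that add atoms: none
Why: SnCl4 chelates the geminal diester and polarises the cyclopropane bond between the aryl-bearing carbon (future C2) and the diester carbon (future C4); the carbonyl oxygen of 14 attacks C2 from the side opposite the departing malonate (SN2-like, within an intimate ion pair) and the tin malonate enolate then adds to the carbon of the resulting O-alkyl oxocarbenium ion, so O1–C2 and C4–C5 form in one operation. The closest known reaction is the Lewis acid-catalysed (3+2) annulation of 2-arylcyclopropane-1,1-diesters with aldehydes, which gives 2,5-cis-tetrahydrofurans with inversion at the donor carbon. The oxolane closes by C4–C5 bond formation, an aldol-type attack of the enolate on an endocyclic C=O+ unit (formally 5-endo-trig, feasible because the electrophile is a cation). C2 is set by inversion of the cyclopropane carbon, C5 by an envelope transition state with both aryl groups and the C3 substituent pseudo-equatorial (2,5-cis), and C3 is carried over unchanged. The step needs inversion at C2 to win over ionisation, and the cis mode of closure; the cis relationship of aryl and CH2OSi in 12 becomes the required 2,3-trans relationship only through inversion, and low temperature with an excess of the electron-rich, nucleophilic aldehyde should keep bimolecular capture ahead of cation formation and of product equilibration.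

Step 9
Reactants: 15 dimethyl (2S,4R,5S)-2-[4-(benzyloxy)-3,5-dimethoxyphenyl]-4-{[(tert-butyldiphenylsilyl)oxy]methyl}-5-(3,4-dimethoxyphenyl)oxolane-3,3-dicarboxylate
Product: 17 methyl (3aR,4S,6S,6aR)-6-[4-(benzyloxy)-3,5-dimethoxyphenyl]-4-(3,4-dimethoxyphenyl)-1-oxotetrahydro-1H,3H-furo[3,4-c]furan-6a-carboxylate (cis-fused lactone), via hydroxy diester 16 (not isolated)
Conditions: TBAF, THF, 0 °C → rt
Reagents that add atoms: none
Why: Fluoride desilylation frees the C3 hydroxymethyl group, which can reach only the ester on its own face of the oxolane, so 5-exo-trig lactonisation selects the ester trans to the C5 aryl and leaves the other ester on the ring-fusion carbon.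

Step 10
Reactants: 17 methyl (3aR,4S,6S,6aR)-6-[4-(benzyloxy)-3,5-dimethoxyphenyl]-4-(3,4-dimethoxyphenyl)-1-oxotetrahydro-1H,3H-furo[3,4-c]furan-6a-carboxylate
Product: 18 (3aR,4S,6R,6aR)-6-[4-(benzyloxy)-3,5-dimethoxyphenyl]-4-(3,4-dimethoxyphenyl)tetrahydro-1H,3H-furo[3,4-c]furan-1-one
Conditions: LiCl, DMSO–H2O, 140 °C
Reagents that add atoms: none
Why: Krapcho dealkoxycarbonylation (chloride SN2 at the ester methyl, loss of CO2) leaves a lactone enolate that can be protonated only to the cis-fused bicyclo[3.3.0] lactone, which fixes the C4 carbon substituent cis to C3–CH2 and trans to the C5 aryl.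

Step 11
Reactants: 18 (3aR,4S,6R,6aR)-6-[4-(benzyloxy)-3,5-dimethoxyphenyl]-4-(3,4-dimethoxyphenyl)tetrahydro-1H,3H-furo[3,4-c]furan-1-one
Product: 19 [(2R,3S,4R,5S)-2-[4-(benzyloxy)-3,5-dimethoxyphenyl]-5-(3,4-dimethoxyphenyl)oxolane-3,4-diyl]dimethanol
Conditions: LiAlH4, THF, 0 °C
Reagents that add atoms: none
Why: Hydride reduction of the lactone to the 1,4-diol touches no stereocentre and leaves the benzyl and oxolane ethers intact.

Step 12
Reactants: 19 [(2R,3S,4R,5S)-2-[4-(benzyloxy)-3,5-dimethoxyphenyl]-5-(3,4-dimethoxyphenyl)oxolane-3,4-diyl]dimethanol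
Product: 20 [(2R,3S,4R,5S)-2-[4-(benzyloxy)-3,5-dimethoxyphenyl]-5-(3,4-dimethoxyphenyl)oxolane-3,4-diyl]bis(methylene) dimethanesulfonate
Conditions: MsCl (3 equiv), Et3N, CH2Cl2, −10 °C
Reagents that add atoms: methanesulfonyl chloride, CS(=O)(=O)Cl
Why: Mesylation through sulfene is fast for both primary alcohols at low temperature, so bis-sulfonylation should outrun intramolecular ether formation from a mono-mesylate.

Step 13
Reactants: 20 [(2R,3S,4R,5S)-2-[4-(benzyloxy)-3,5-dimethoxyphenyl]-5-(3,4-dimethoxyphenyl)oxolane-3,4-diyl]bis(methylene) dimethanesulfonate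
Product: 21 (2R,3R,4S,5S)-2-[4-(benzyloxy)-3,5-dimethoxyphenyl]-5-(3,4-dimethoxyphenyl)-3,4-dimethyloxolane
Conditions: LiEt3BH, THF, 0 → 60 °C
Reagents that add atoms: none
Why: SN2 hydride displacement of the two primary mesylates by lithium triethylborohydride gives the two methyl groups, while aryl, benzyl and oxolane ether C–O bonds are inert to hydride.

Step 14
Reactants: 21 (2R,3R,4S,5S)-2-[4-(benzyloxy)-3,5-dimethoxyphenyl]-5-(3,4-dimethoxyphenyl)-3,4-dimethyloxolane
Product: 22 4-[(2R,3R,4S,5S)-5-(3,4-dimethoxyphenyl)-3,4-dimethyloxolan-2-yl]-2,6-dimethoxyphenol (target)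
Conditions: H2 (1 atm), 10% Pd/C, EtOAc, rt
Reagents that add atoms: none
Why: Catalytic hydrogenolysis of the aryl benzyl ether in a neutral solvent at atmospheric pressure is much faster than cleavage of the dialkyl benzylic C–O bonds of the oxolane, so the reaction is stopped once the phenol is free.

**Compound list**

1 | methyl (4S)-2,2-dimethyl-1,3-dioxolane-4-carboxylate | COC(=O)[C@@H]1COC(C)(C)O1 | starting material
2 | (4S)-N-methoxy-N,2,2-trimethyl-1,3-dioxolane-4-carboxamide | CON(C)C(=O)[C@@H]1COC(C)(C)O1 | intermediate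
3 | 3,4-dimethoxyphenylmagnesium bromide | COc1ccc([Mg]Br)cc1OC | starting material
4 | (3,4-dimethoxyphenyl)[(4S)-2,2-dimethyl-1,3-dioxolan-4-yl]methanone | COc1ccc(cc1OC)C(=O)[C@@H]2COC(C)(C)O2 | intermediate (not isolated)
5 | (2S)-1-(3,4-dimethoxyphenyl)-2,3-dihydroxypropan-1-one | COc1ccc(cc1OC)C(=O)[C@@H](O)CO | intermediate
6 | (2S)-3-[(tert-butyldiphenylsilyl)oxy]-1-(3,4-dimethoxyphenyl)-2-hydroxypropan-1-one | COc1ccc(cc1OC)C(=O)[C@@H](O)CO[Si](c2ccccc2)(c3ccccc3)C(C)(C)C | intermediate
7 | (1R,2S)-3-[(tert-butyldiphenylsilyl)oxy]-1-(3,4-dimethoxyphenyl)propane-1,2-diol (erythro) | COc1ccc(cc1OC)[C@@H](O)[C@@H](O)CO[Si](c2ccccc2)(c3ccccc3)C(C)(C)C | intermediate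
8 | (4S,5R)-4-{[(tert-butyldiphenylsilyl)oxy]methyl}-5-(3,4-dimethoxyphenyl)-1,3,2-dioxathiolane 2-oxide (cis; both epimers at sulfur) | COc1ccc(cc1OC)[C@H]2OS(=O)O[C@H]2CO[Si](c3ccccc3)(c4ccccc4)C(C)(C)C | intermediate (not isolated)
9 | (4S,5R)-4-{[(tert-butyldiphenylsilyl)oxy]methyl}-5-(3,4-dimethoxyphenyl)-1,3,2-dioxathiolane 2,2-dioxide (cis) | COc1ccc(cc1OC)[C@H]2OS(=O)(=O)O[C@H]2CO[Si](c3ccccc3)(c4ccccc4)C(C)(C)C | intermediate
10 | dimethyl malonate | COC(=O)CC(=O)OC | starting material
11 | sodium (2R,3S)-1-[(tert-butyldiphenylsilyl)oxy]-3-(3,4-dimethoxyphenyl)-4,4-bis(methoxycarbonyl)butan-2-yl sulfate | COc1ccc(cc1OC)[C@H](C(C(=O)OC)C(=O)OC)[C@@H](OS(=O)(=O)[O-])CO[Si](c2ccccc2)(c3ccccc3)C(C)(C)C.[Na+] | intermediate (not isolated)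
12 | dimethyl (2R,3R)-2-{[(tert-butyldiphenylsilyl)oxy]methyl}-3-(3,4-dimethoxyphenyl)cyclopropane-1,1-dicarboxylate (aryl and silyloxymethyl cis) | COc1ccc(cc1OC)[C@H]2[C@@H](CO[Si](c3ccccc3)(c4ccccc4)C(C)(C)C)C2(C(=O)OC)C(=O)OC | intermediate
13 | syringaldehyde (4-hydroxy-3,5-dimethoxybenzaldehyde) | COc1cc(C=O)cc(OC)c1O | starting material
14 | 4-(benzyloxy)-3,5-dimethoxybenzaldehyde | O=Cc1cc(OC)c(OCc2ccccc2)c(OC)c1 | intermediate
15 | dimethyl (2S,4R,5S)-2-[4-(benzyloxy)-3,5-dimethoxyphenyl]-4-{[(tert-butyldiphenylsilyl)oxy]methyl}-5-(3,4-dimethoxyphenyl)oxolane-3,3-dicarboxylate | COc1ccc(cc1OC)[C@@H]2[C@@H](CO[Si](c3ccccc3)(c4ccccc4)C(C)(C)C)C(C(=O)OC)(C(=O)OC)[C@H](c5cc(OC)c(OCc6ccccc6)c(OC)c5)O2 | intermediate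
16 | dimethyl (2S,4R,5S)-2-[4-(benzyloxy)-3,5-dimethoxyphenyl]-5-(3,4-dimethoxyphenyl)-4-(hydroxymethyl)oxolane-3,3-dicarboxylate | COc1ccc(cc1OC)[C@@H]2[C@@H](CO)C(C(=O)OC)(C(=O)OC)[C@H](c3cc(OC)c(OCc4ccccc4)c(OC)c3)O2 | intermediate (not isolated)
17 | methyl (3aR,4S,6S,6aR)-6-[4-(benzyloxy)-3,5-dimethoxyphenyl]-4-(3,4-dimethoxyphenyl)-1-oxotetrahydro-1H,3H-furo[3,4-c]furan-6a-carboxylate | COc1ccc([C@H]2O[C@@H](c3cc(OC)c(OCc4ccccc4)c(OC)c3)[C@](C(=O)OC)(C(=O)OC5)[C@@H]25)cc1OC | intermediate
18 | (3aR,4S,6R,6aR)-6-[4-(benzyloxy)-3,5-dimethoxyphenyl]-4-(3,4-dimethoxyphenyl)tetrahydro-1H,3H-furo[3,4-c]furan-1-one | COc1ccc([C@H]2O[C@@H](c3cc(OC)c(OCc4ccccc4)c(OC)c3)[C@H](C(=O)OC5)[C@@H]25)cc1OC | intermediate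
19 | [(2R,3S,4R,5S)-2-[4-(benzyloxy)-3,5-dimethoxyphenyl]-5-(3,4-dimethoxyphenyl)oxolane-3,4-diyl]dimethanol | COc1ccc([C@H]2O[C@@H](c3cc(OC)c(OCc4ccccc4)c(OC)c3)[C@H](CO)[C@@H]2CO)cc1OC | intermediate
20 | [(2R,3S,4R,5S)-2-[4-(benzyloxy)-3,5-dimethoxyphenyl]-5-(3,4-dimethoxyphenyl)oxolane-3,4-diyl]bis(methylene) dimethanesulfonate | COc1ccc([C@H]2O[C@@H](c3cc(OC)c(OCc4ccccc4)c(OC)c3)[C@H](COS(C)(=O)=O)[C@@H]2COS(C)(=O)=O)cc1OC | intermediate
21 | (2R,3R,4S,5S)-2-[4-(benzyloxy)-3,5-dimethoxyphenyl]-5-(3,4-dimethoxyphenyl)-3,4-dimethyloxolane | COc1ccc([C@H]2O[C@@H](c3cc(OC)c(OCc4ccccc4)c(OC)c3)[C@H](C)[C@@H]2C)cc1OC | intermediate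
22 | 4-[(2R,3R,4S,5S)-5-(3,4-dimethoxyphenyl)-3,4-dimethyloxolan-2-yl]-2,6-dimethoxyphenol | COc1ccc([C@H]2O[C@@H](c3cc(OC)c(O)c(OC)c3)[C@H](C)[C@@H]2C)cc1OC | target

**Step count and risks**

Total: 14 steps. Longest linear sequence: 13 steps (1 to 22 by steps 1–6 and 8–14; step 7 is a one-step side branch).

Steps most likely to fail:

1. Step 8 (key annulation). What may go wrong: the Lewis acid opens the very electron-rich cyclopropane to a free benzylic cation–malonate ion pair before the aldehyde engages, so the inversion pathway is lost and the configuration at C2 leaks to the 2,3-cis oxolane. The bulky cis silyloxymethyl group slows the backside approach and makes this leak more competitive. Fallback: it sets out from 12. TBAF in THF removes the silyl group and the freed hydroxymethyl group closes onto the ester on its own face, giving methyl (1S,5R,6R)-6-(3,4-dimethoxyphenyl)-2-oxo-3-oxabicyclo[3.1.0]hexane-1-carboxylate F1. In this lactone-fused donor–acceptor cyclopropane the C3 substituent is tied back, the acceptor carbon still carries two chelating carbonyl groups, and the extra ring strain should allow annulation with 14 at lower temperature (Sn(OTf)2 or Sc(OTf)3, CH2Cl2). The product of that annulation is lactone ester 17, where the fallback comes back to the route with the desilylation already done.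

2. Step 5 (cyclic sulfate). What may go wrong: the benzylic C–O bond of the electron-rich cyclic sulfite or sulfate ionises (epimerisation at the benzylic carbon, rearrangement to carbonyl compounds), and RuO4 attacks the dimethoxyarene. Fallback: it sets out from dimethyl malonate 10 and makes the benzylic C–C bond by conjugate addition instead of by substitution. Addition of 10 to commercial (E)-3,4-dimethoxycinnamaldehyde under diarylprolinol silyl ether (iminium) catalysis, with the catalyst enantiomer that gives the (S)-adduct, leads to dimethyl 2-[(1S)-1-(3,4-dimethoxyphenyl)-3-oxopropyl]propanedioate F2. Enamine-catalysed α-chlorination with N-chlorosuccinimide under catalyst control gives dimethyl 2-[(1S,2R)-2-chloro-1-(3,4-dimethoxyphenyl)-3-oxopropyl]propanedioate F3, which is reduced in the same flask with NaBH4 to dimethyl 2-[(1S,2R)-2-chloro-1-(3,4-dimethoxyphenyl)-3-hydroxypropyl]propanedioate F4. Silylation (TBDPSCl, imidazole) gives dimethyl 2-[(1S,2R)-3-[(tert-butyldiphenylsilyl)oxy]-2-chloro-1-(3,4-dimethoxyphenyl)propyl]propanedioate F5. NaH in THF then closes the three-membered ring by 3-exo-tet displacement of chloride with inversion, which comes back to the route at cyclopropane 12 without any benzylic leaving group.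

3. Step 10 (Krapcho). What may go wrong: at 140 °C the lactone enolate formed on decarboxylation expels the ring oxygen from C5 (E1cB ring opening), which would epimerise C5 on re-closure or lead to an alkylidene lactone. Fallback: it sets out from 17. LiOH in aqueous THF hydrolyses the methyl ester (the lactone opens reversibly), and acidification re-closes the lactone to give (3aR,4S,6S,6aR)-6-[4-(benzyloxy)-3,5-dimethoxyphenyl]-4-(3,4-dimethoxyphenyl)-1-oxotetrahydro-1H,3H-furo[3,4-c]furan-6a-carboxylic acid F6. This β-carbonyl acid should lose CO2 on warming in toluene through a cyclic transition state and an enol, with no free enolate, and ketonisation to the cis-fused lactone comes back to the route at 18.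

**Further compounds**

F1 | step 8 | methyl (1S,5R,6R)-6-(3,4-dimethoxyphenyl)-2-oxo-3-oxabicyclo[3.1.0]hexane-1-carboxylate | COc1ccc(cc1OC)[C@H]2[C@H]3COC(=O)[C@@]23C(=O)OC
F2 | step 5 | dimethyl 2-[(1S)-1-(3,4-dimethoxyphenyl)-3-oxopropyl]propanedioate | COc1ccc(cc1OC)[C@H](C(C(=O)OC)C(=O)OC)CC=O
F3 | step 5 | dimethyl 2-[(1S,2R)-2-chloro-1-(3,4-dimethoxyphenyl)-3-oxopropyl]propanedioate | COc1ccc(cc1OC)[C@H](C(C(=O)OC)C(=O)OC)[C@@H](Cl)C=O
F4 | step 5 | dimethyl 2-[(1S,2R)-2-chloro-1-(3,4-dimethoxyphenyl)-3-hydroxypropyl]propanedioate | COc1ccc(cc1OC)[C@H](C(C(=O)OC)C(=O)OC)[C@@H](Cl)CO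
F5 | step 5 | dimethyl 2-[(1S,2R)-3-[(tert-butyldiphenylsilyl)oxy]-2-chloro-1-(3,4-dimethoxyphenyl)propyl]propanedioate | COc1ccc(cc1OC)[C@H](C(C(=O)OC)C(=O)OC)[C@@H](Cl)CO[Si](c2ccccc2)(c3ccccc3)C(C)(C)C
F6 | step 10 | (3aR,4S,6S,6aR)-6-[4-(benzyloxy)-3,5-dimethoxyphenyl]-4-(3,4-dimethoxyphenyl)-1-oxotetrahydro-1H,3H-furo[3,4-c]furan-6a-carboxylic acid | COc1ccc([C@H]2O[C@@H](c3cc(OC)c(OCc4ccccc4)c(OC)c3)[C@](C(=O)O)(C(=O)OC5)[C@@H]25)cc1OC
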